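**Strategy**

The α-methylene-γ-butyrolactone is cut where it meets the ten-membered ring: at C11–C12 (methylene-bearing carbon to lactone carbonyl) and at C6–C7 (lactone carbinol carbon to ring-fusion carbon; germacrane locants, ring C1–C10, lactone O–C6–C7–C11(=C13)–C12). Read backwards, C7=C11=C13 is a terminal allene, C12 is CO2 and C6 is the carbonyl carbon of an E-enal. Nickel-mediated carboxylation of the allene gives a 2-carboxylatoallylnickel that adds through C7 to the tethered enal, so one operation closes the 1(10)Z,4E-cyclodecadiene and, on acidification, the trans-fused lactone, setting C6 and C7 under control of C8. The precursor is an acyclic allenyl enal that already carries C2, C8 and C9 and both ring alkenes.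

Key step: step 15

**Remarks and assumptions**

- Macrocyclic compounds are described with the germacrane locants defined above; acyclic intermediates carry their own chain locants.
- Assumption: the γ-hydroxy acid released from nickel lactonises under mild acid.
- Assumption: where an enantiomeric catalyst is named, the antipode is the one expected to give the stated configuration on the usual model; the other antipode is used if the sense proves opposite.

**Route**

Step 1
Reactants: 1 but-2-yn-1-ol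
Product: 2 (Z)-3-iodobut-2-en-1-ol
Conditions: NaAlH2(OCH2CH2OMe)2 (Red-Al), THF, 0 °C to rt; EtOAc; I2, −78 to 0 °C
Reagents that add atoms: iodine, II
Why: Hydroxyl-directed trans-hydroalumination of the propargylic alcohol and iodinolysis with retention place iodine on the distal carbon cis to CH2OH, which fixes the later C1=C10 Z geometry.

Step 2
Reactants: 2 (Z)-3-iodobut-2-en-1-ol
Product: 3 (Z)-3-iodobut-2-enal
Conditions: MnO2, CH2Cl2, rt, dark; used at once
Reagents that add atoms: none
Why: Allylic oxidation with MnO2 under neutral conditions should keep the Z geometry of the β-iodoenal.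

Step 3
Reactants: 4 ethyl 3-methylbut-2-enoate
Product: 5 tert-butyl[(1-ethoxy-3-methylbuta-1,3-dien-1-yl)oxy]dimethylsilane
Conditions: LiN(iPr)2, THF, −78 °C; TBSCl, DMPU, −78 °C to rt
Reagents that add atoms: tert-butyldimethylsilyl chloride, CC(C)(C)[Si](C)(C)Cl
Why: γ-Deprotonation of the senecioate and O-silylation give the silyl dienol ether needed for the vinylogous aldol.

Step 4
Reactants: 3 (Z)-3-iodobut-2-enal; 5 silyl dienol ether
Product: 6 ethyl (2E,5S,6Z)-5-hydroxy-7-iodo-3-methylocta-2,6-dienoate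
Conditions: SiCl4, (S,S)-binaphthyldiamine-derived bisphosphoramide (cat.), iPr2NEt (cat.), CH2Cl2, −78 °C; aq. NaHCO3/KF
Reagents that add atoms: none
Why: Catalytic enantioselective vinylogous Mukaiyama aldol (Lewis-base-activated SiCl4): γ-attack on the Si face of the aldehyde should set C2 as S and give the E-trisubstituted enoate (future C4=C5).

Step 5
Reactants: 6 hydroxy ester
Product: 7 ethyl (2E,5S,6Z)-5-[(tert-butyldimethylsilyl)oxy]-7-iodo-3-methylocta-2,6-dienoate
Conditions: TBSCl, imidazole, DMF, rt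
Reagents that add atoms: tert-butyldimethylsilyl chloride, CC(C)(C)[Si](C)(C)Cl
Why: Standard silyl ether formation protects the C2 hydroxyl that is freed only in the last step.

Step 6
Reactants: 7 silyl ether ester
Product: 8 (2E,5S,6Z)-5-[(tert-butyldimethylsilyl)oxy]-7-iodo-3-methylocta-2,6-dien-1-ol
Conditions: iBu2AlH, CH2Cl2, −78 °C; Rochelle salt
Reagents that add atoms: none
Why: 1,2-Reduction of the enoate by DIBAL-H gives the allylic alcohol (future C6) without touching the vinyl iodide or the silyl ether.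

Step 7
Reactants: 9 (S)-2,2-dimethyl-1,3-dioxolane-4-carbaldehyde
Product: 10 (R)-4-ethynyl-2,2-dimethyl-1,3-dioxolane
Conditions: dimethyl (1-diazo-2-oxopropyl)phosphonate, K2CO3, MeOH, 0 °C to rt
Reagents that add atoms: dimethyl (1-diazo-2-oxopropyl)phosphonate, COP(=O)(OC)C(=[N+]=[N-])C(C)=O
Why: Seyferth–Gilbert homologation with the Ohira–Bestmann reagent converts the aldehyde into the terminal alkyne under mild base, leaving the stereocentre (future C8) intact.

Step 8
Reactants: 10 (R)-4-ethynyl-2,2-dimethyl-1,3-dioxolane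
Product: 12 (4R)-4-ethynyl-2-(4-methoxyphenyl)-1,3-dioxolane (acetal epimers), via (R)-but-3-yne-1,2-diol 11 (not isolated)
Conditions: p-TsOH (cat.), MeOH, rt; evaporate; 4-MeOC6H4CH(OMe)2, CSA (cat.), CH2Cl2, rt
Reagents that add atoms: 4-methoxybenzaldehyde dimethyl acetal, COc1ccc(C(OC)OC)cc1
Why: Acid-catalysed transacetalisation exchanges the acetonide for the p-methoxybenzylidene acetal that carries the later PMB group.

Step 9
Reactants: 12 p-methoxybenzylidene acetal
Product: 13 (R)-2-[(4-methoxybenzyl)oxy]but-3-yn-1-ol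
Conditions: iBu2AlH, CH2Cl2, −78 to 0 °C
Reagents that add atoms: none
Why: Regioselective reductive acetal opening: DIBAL-H coordinates the less hindered primary oxygen, so the PMB ether should remain on the secondary oxygen (future O8).

Step 10
Reactants: 13 (R)-2-[(4-methoxybenzyl)oxy]but-3-yn-1-ol
Product: 14 (R)-2-[(4-methoxybenzyl)oxy]penta-3,4-dien-1-ol
Conditions: (CH2O)n, CuI, Cy2NH, 1,4-dioxane, reflux
Reagents that add atoms: paraformaldehyde (as formaldehyde), C=O
Why: Crabbé homologation (Mannich reaction, then copper-assisted 1,5-hydride transfer) turns the terminal alkyne into the terminal allene C7=C11=C13 without touching the adjacent stereocentre.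

Step 11
Reactants: 14 allenyl alcohol
Product: 15 (R)-2-[(4-methoxybenzyl)oxy]penta-3,4-dienal
Conditions: Dess–Martin periodinane, NaHCO3, CH2Cl2, 0 °C; used crude at once
Reagents that add atoms: none
Why: Dess–Martin oxidation is neutral and fast, which should limit enolisation of the α-alkoxy allenyl aldehyde.

Step 12
Reactants: 8 vinyl iodide alcohol; 15 allenyl aldehyde
Product: 18 (2E,5S,6Z,8R,9R)-5-[(tert-butyldimethylsilyl)oxy]-9-[(4-methoxybenzyl)oxy]-3,7-dimethyldodeca-2,6,10,11-tetraene-1,8-diol, via dilithio alkoxide 16 (not isolated), via vinylmagnesium bromide 17 (not isolated)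
Conditions: t-BuLi (3.1 equiv), Et2O, −78 °C; MgBr2·OEt2; 15, CH2Cl2, −78 °C; aq. NH4Cl
Reagents that add atoms: none
Why: Iodine–lithium exchange with retention of the Z geometry, transmetalation to magnesium and Cram-chelate-controlled addition to the α-PMB-oxy aldehyde should give the syn (threo) 8,9-diol monoether, setting C9 as R.

Step 13
Reactants: 18 diol
Product: 19 1,8-bis(triethylsilyl) ether of 18
Conditions: TESOTf, 2,6-lutidine, CH2Cl2, −78 to 0 °C
Reagents that add atoms: triethylsilyl trifluoromethanesulfonate, CC[Si](CC)(CC)OS(=O)(=O)C(F)(F)F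
Why: Silyl triflate silylation covers both the primary allylic and the hindered secondary hydroxyl in one operation.

Step 14
Reactants: 19 bis(triethylsilyl) ether
Product: 20 (2E,5S,6Z,8R,9R)-5-[(tert-butyldimethylsilyl)oxy]-9-[(4-methoxybenzyl)oxy]-3,7-dimethyl-8-[(triethylsilyl)oxy]dodeca-2,6,10,11-tetraenal
Conditions: (COCl)2, DMSO, CH2Cl2, −78 to −30 °C; Et3N, −78 to 0 °C
Reagents that add atoms: none
Why: Swern oxidation acts directly on primary triethylsilyl ethers and leaves secondary silyl ethers, so the E-enal (C6) should be unveiled without a separate deprotection.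

Step 15
Reactants: 20 allenyl enal
Product: 23 (1(10)Z,4E)-2-(tert-butyldimethylsilyloxy)-8-(4-methoxybenzyloxy)-9-(triethylsilyloxy)germacra-1(10),4,11(13)-trien-12,6-olide (stereocentres as in 29, 6,7-trans lactone), via nickelalactone 21 (not isolated), via hydroxy acid 22 (not isolated)
Conditions: Ni(cod)2 (1.5 equiv), DBU, CO2 (1 atm), THF, 0 °C, slow addition of 20 (2 mM); cold 1 M HCl; PPTS (cat.), CH2Cl2, rt
Reagents that add atoms: carbon dioxide, O=C=O
Why: Proposed new method: zerovalent nickel couples CO2 with the terminal allene (oxidative cyclisation, CO2 carbon to the central carbon C11) to give the DBU-ligated nickelalactone 21, a 2-carboxylatoallylnickel whose C13-bound σ-form adds through C7 to the tethered enal carbonyl C6 in a six-membered chair transition state; acid then releases hydroxy acid 22, which lactonises. The closest known reaction types are the nickel-promoted carboxylation/cyclisation of allenyl aldehydes under CO2, shown for small carbocycles, and the intramolecular Barbier closure of 2-(alkoxycarbonyl)allyl metals onto enals used for ten-membered germacranolide rings; new here is the ten-membered closure by the nickel species. The carbocycle closes by 10-exo-trig addition of C7 to the C6 carbonyl, the lactone by 5-exo-trig acyl substitution of O6 at C12. C7 is controlled by C8: allylic 1,3-strain holds H8 in the plane of the C7=C11 bond and the carbonyl is delivered on the face carrying the C8–C9 tether, anti to the PMB ether; C6 follows from the chair with the (E)-alkylidene, which gives the 6,7-anti (trans-lactone) relationship. The step needs CO2 at C11, C–C bond formation at C7 and not C13 (ten- not twelve-membered ring), 1,2- not 1,4-addition to the enal and no ionisation of allylic C–O bonds; the monosubstituted allene, the SE2′ path from nickel on unhindered C13 and ether or silyl ether protection (no allylic or allenylic esters) should secure these, with the preformed 1(10)Z and 4E alkenes as turn elements.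

Step 16
Reactants: 23 PMB-protected lactone
Product: 24 8-hydroxy lactone (2-O-TBS, 9-O-TES; stereocentres as in 29)
Conditions: DDQ, CH2Cl2/pH 7 buffer, 0 °C
Reagents that add atoms: none
Why: Oxidative cleavage of the PMB ether by DDQ is neutral and should leave silyl ethers, the diene and the α-methylene lactone untouched.

Step 17
Reactants: 24 8-hydroxy lactone; 25 angelic acid, (Z)-2-methylbut-2-enoic acid
Product: 26 8-O-angeloyl lactone (2-O-TBS, 9-O-TES)
Conditions: 25, 2,4,6-trichlorobenzoyl chloride, Et3N, toluene, rt; then 24, toluene, 75 °C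
Reagents that add atoms: none
Why: Yamaguchi esterification through the mixed anhydride, run without DMAP, should acylate the hindered C8 hydroxyl while keeping the Z (angelate) geometry.

Step 18
Reactants: 26 8-O-angeloyl lactone
Product: 27 9-hydroxy 8-O-angeloyl lactone (2-O-TBS)
Conditions: HF·pyridine, pyridine, THF, 0 °C
Reagents that add atoms: none
Why: Buffered HF·pyridine removes the secondary triethylsilyl ether selectively in the presence of the more robust tert-butyldimethylsilyl ether.

Step 19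
Reactants: 27 9-hydroxy lactone
Product: 28 9-O-acetyl 8-O-angeloyl lactone (2-O-TBS)
Conditions: Ac2O, pyridine, DMAP (cat.), CH2Cl2, 0 °C to rt
Reagents that add atoms: acetic anhydride, CC(=O)OC(C)=O
Why: Standard acetylation of the allylic C9 hydroxyl; the conjugated, hindered angelate is not expected to migrate under these conditions.

Step 20
Reactants: 28 silyl-protected diester
Product: 29 (3aS,4R,5R,6Z,8S,10E,11aR)-5-acetoxy-8-hydroxy-6,10-dimethyl-3-methylidene-2-oxo-2,3,3a,4,5,8,9,11a-octahydrocyclodeca[b]furan-4-yl (2Z)-2-methylbut-2-enoate (target)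
Conditions: HF·pyridine, THF, rt
Reagents that add atoms: none
Why: Acidic fluoride desilylation frees the C2 hydroxyl without base, so the esters and the α-methylene lactone should survive.

**Compound list**

1 | but-2-yn-1-ol | CC#CCO | starting material
2 | (Z)-3-iodobut-2-en-1-ol | OC/C=C(/C)I | intermediate
3 | (Z)-3-iodobut-2-enal | O=C/C=C(/C)I | intermediate
4 | ethyl 3-methylbut-2-enoate | CCOC(=O)C=C(C)C | starting material
5 | tert-butyl[(1-ethoxy-3-methylbuta-1,3-dien-1-yl)oxy]dimethylsilane | CCOC(O[Si](C)(C)C(C)(C)C)=CC(C)=C | intermediate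
6 | ethyl (2E,5S,6Z)-5-hydroxy-7-iodo-3-methylocta-2,6-dienoate | CCOC(=O)/C=C(\C)C[C@H](O)/C=C(/C)I | intermediate
7 | ethyl (2E,5S,6Z)-5-[(tert-butyldimethylsilyl)oxy]-7-iodo-3-methylocta-2,6-dienoate | CCOC(=O)/C=C(\C)C[C@H](O[Si](C)(C)C(C)(C)C)/C=C(/C)I | intermediate
8 | (2E,5S,6Z)-5-[(tert-butyldimethylsilyl)oxy]-7-iodo-3-methylocta-2,6-dien-1-ol | OC/C=C(\C)C[C@H](O[Si](C)(C)C(C)(C)C)/C=C(/C)I | intermediate
9 | (S)-2,2-dimethyl-1,3-dioxolane-4-carbaldehyde | O=C[C@@H]1COC(C)(C)O1 | starting material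
10 | (R)-4-ethynyl-2,2-dimethyl-1,3-dioxolane | C#C[C@@H]1COC(C)(C)O1 | intermediate
11 | (R)-but-3-yne-1,2-diol | C#C[C@@H](O)CO | intermediate
12 | (4R)-4-ethynyl-2-(4-methoxyphenyl)-1,3-dioxolane (acetal epimers) | C#C[C@@H]1COC(c2ccc(OC)cc2)O1 | intermediate
13 | (R)-2-[(4-methoxybenzyl)oxy]but-3-yn-1-ol | C#C[C@@H](OCc1ccc(OC)cc1)CO | intermediate
14 | (R)-2-[(4-methoxybenzyl)oxy]penta-3,4-dien-1-ol | C=C=C[C@@H](OCc1ccc(OC)cc1)CO | intermediate
15 | (R)-2-[(4-methoxybenzyl)oxy]penta-3,4-dienal | C=C=C[C@@H](OCc1ccc(OC)cc1)C=O | intermediate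
16 | lithium (2E,5S,6E)-5-[(tert-butyldimethylsilyl)oxy]-7-lithio-3-methylocta-2,6-dien-1-olate | [Li]OC/C=C(\C)C[C@H](O[Si](C)(C)C(C)(C)C)/C=C(/C)[Li] | intermediate
17 | bromomagnesium analogue of 16 (vinyl–MgBr, lithium alkoxide) | [Li]OC/C=C(\C)C[C@H](O[Si](C)(C)C(C)(C)C)/C=C(/C)[Mg]Br | intermediate
18 | (2E,5S,6Z,8R,9R)-5-[(tert-butyldimethylsilyl)oxy]-9-[(4-methoxybenzyl)oxy]-3,7-dimethyldodeca-2,6,10,11-tetraene-1,8-diol | OC/C=C(\C)C[C@H](O[Si](C)(C)C(C)(C)C)/C=C(/C)[C@@H](O)[C@H](OCc1ccc(OC)cc1)C=C=C | intermediate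
19 | 1,8-bis(triethylsilyl) ether of 18 | CC[Si](CC)(CC)OC/C=C(\C)C[C@H](O[Si](C)(C)C(C)(C)C)/C=C(/C)[C@@H](O[Si](CC)(CC)CC)[C@H](OCc1ccc(OC)cc1)C=C=C | intermediate
20 | (2E,5S,6Z,8R,9R)-5-[(tert-butyldimethylsilyl)oxy]-9-[(4-methoxybenzyl)oxy]-3,7-dimethyl-8-[(triethylsilyl)oxy]dodeca-2,6,10,11-tetraenal | O=C/C=C(\C)C[C@H](O[Si](C)(C)C(C)(C)C)/C=C(/C)[C@@H](O[Si](CC)(CC)CC)[C@H](OCc1ccc(OC)cc1)C=C=C | intermediate
21 | DBU-ligated (E)-alkylidene oxanickelacyclopentanone of divalent nickel formed from the allene of 20 and CO2 (ligands omitted) | O=C/C=C(\C)C[C@H](O[Si](C)(C)C(C)(C)C)/C=C(/C)[C@@H](O[Si](CC)(CC)CC)[C@H](OCc1ccc(OC)cc1)/C=C1\C(=O)O[Ni]C1 | intermediate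
22 | 2-[(1(10)Z,4E)-6-hydroxy-2-(tert-butyldimethylsilyloxy)-8-(4-methoxybenzyloxy)-9-(triethylsilyloxy)-4,10-dimethylcyclodeca-1(10),4-dien-7-yl]acrylic acid (germacrane locants, stereocentres as in 29) | O[C@@H]1/C=C(\C)C[C@H](O[Si](C)(C)C(C)(C)C)/C=C(/C)[C@@H](O[Si](CC)(CC)CC)[C@H](OCc2ccc(OC)cc2)[C@H]1C(=C)C(O)=O | intermediate
23 | (1(10)Z,4E)-2-(tert-butyldimethylsilyloxy)-8-(4-methoxybenzyloxy)-9-(triethylsilyloxy)germacra-1(10),4,11(13)-trien-12,6-olide (stereocentres as in 29) | C=C1C(=O)O[C@@H]2/C=C(\C)C[C@H](O[Si](C)(C)C(C)(C)C)/C=C(/C)[C@@H](O[Si](CC)(CC)CC)[C@H](OCc3ccc(OC)cc3)[C@@H]12 | intermediate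
24 | 8-hydroxy analogue of 23 (2-O-TBS, 9-O-TES) | C=C1C(=O)O[C@@H]2/C=C(\C)C[C@H](O[Si](C)(C)C(C)(C)C)/C=C(/C)[C@@H](O[Si](CC)(CC)CC)[C@H](O)[C@@H]12 | intermediate
25 | angelic acid, (Z)-2-methylbut-2-enoic acid | C/C=C(/C)C(O)=O | starting material
26 | 8-O-angeloyl lactone (2-O-TBS, 9-O-TES) | C=C1C(=O)O[C@@H]2/C=C(\C)C[C@H](O[Si](C)(C)C(C)(C)C)/C=C(/C)[C@@H](O[Si](CC)(CC)CC)[C@H](OC(=O)/C(C)=C\C)[C@@H]12 | intermediate
27 | 9-hydroxy 8-O-angeloyl lactone (2-O-TBS) | C=C1C(=O)O[C@@H]2/C=C(\C)C[C@H](O[Si](C)(C)C(C)(C)C)/C=C(/C)[C@@H](O)[C@H](OC(=O)/C(C)=C\C)[C@@H]12 | intermediate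
28 | 9-O-acetyl 8-O-angeloyl lactone (2-O-TBS) | C=C1C(=O)O[C@@H]2/C=C(\C)C[C@H](O[Si](C)(C)C(C)(C)C)/C=C(/C)[C@@H](OC(C)=O)[C@H](OC(=O)/C(C)=C\C)[C@@H]12 | intermediate
29 | (3aS,4R,5R,6Z,8S,10E,11aR)-5-acetoxy-8-hydroxy-6,10-dimethyl-3-methylidene-2-oxo-2,3,3a,4,5,8,9,11a-octahydrocyclodeca[b]furan-4-yl (2Z)-2-methylbut-2-enoate | C=C1C(=O)O[C@@H]2/C=C(\C)C[C@H](O)/C=C(/C)[C@@H](OC(C)=O)[C@H](OC(=O)/C(C)=C\C)[C@@H]12 | target

**Step count**

Total steps: 20. Longest linear sequence: 14 steps (steps 1, 2, 4–6, 12–20; the arm through steps 7–11 and 12–20 is also 14).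

**Steps most likely to fail**

1. Step 15 (Proposed new method). The macrocyclisation may lose to oligomerisation, zerovalent nickel may engage the enal instead of the allene, or the carbonyl may be delivered to the wrong face of C7 or C6. The fallback uses known chemistry throughout: C11–C12 is made first and the ring is closed by the chromium-mediated intramolecular Barbier reaction established for germacranolides. It sets out from 13 and 8 and returns at 23.
   - Dess–Martin oxidation of 13 gives (R)-2-[(4-methoxybenzyl)oxy]but-3-ynal F1.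
   - Chelation-controlled addition of vinylmagnesium species 17 (from 8, as in step 12) gives the alkynyl diol F2.
   - TESOTf/2,6-lutidine gives the bis(triethylsilyl) ether F3.
   - n-BuLi then methyl chloroformate gives the ynoate F4.
   - Conjugate hydroalumination (iBu2AlH/HMPA) with formaldehyde trapping gives the 2-(hydroxymethyl)enoate F5.
   - CBr4/PPh3 gives the allylic bromide F6.
   - Swern oxidation of the primary silyl ether gives the bromo enal F7.
   - CrCl2 in THF/DMF at high dilution closes the ten-membered ring through C7; the chromium alkoxide lactonises onto the methyl ester to give 23.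

2. Step 12. The basic organometallic may enolise and isomerise the α-alkoxy allenyl aldehyde, the Z-γ-silyloxy vinyl anion may undergo 1,4 O-to-C silyl migration, and chelation control may be weak, eroding the 8,9-syn selectivity. The fallback replaces aldehyde addition by acylation and reagent-controlled reduction. It sets out from 14 and 8 and returns at 18.
   - TEMPO/PhI(OAc)2 in MeCN–H2O oxidises 14 to (R)-2-[(4-methoxybenzyl)oxy]penta-3,4-dienoic acid F8.
   - EDC with N,O-dimethylhydroxylamine gives the Weinreb amide F9.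
   - Addition of dilithio species 16 (from 8) gives the enone F10.
   - Corey–Bakshi–Shibata reduction (oxazaborolidine antipode chosen for the 9R carbinol, BH3·SMe2) gives 18.

3. Step 17. Activation may isomerise the angeloyl group to tigloyl, acylation of the hindered C8 hydroxyl may stall, and base may induce translactonisation of the free 8-hydroxy lactone towards the 8,12-olide. The fallback builds the Z-enoate on the substrate. It sets out from 24 and returns at 26.
   - DCC-mediated esterification of 24 with 2-[bis(2,2,2-trifluoroethoxy)phosphoryl]propanoic acid at room temperature gives the phosphonate ester F11.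
   - Still–Gennari olefination with acetaldehyde (KN(SiMe3)2, 18-crown-6, THF, −78 °C) gives the (Z)-2-methylbut-2-enoate 26.

**Further compounds**

F1 | step 15 | (R)-2-[(4-methoxybenzyl)oxy]but-3-ynal | C#C[C@@H](OCc1ccc(OC)cc1)C=O
F2 | step 15 | (2E,5S,6Z,8R,9R)-5-[(tert-butyldimethylsilyl)oxy]-9-[(4-methoxybenzyl)oxy]-3,7-dimethylundeca-2,6-dien-10-yne-1,8-diol | OC/C=C(\C)C[C@H](O[Si](C)(C)C(C)(C)C)/C=C(/C)[C@@H](O)[C@H](OCc1ccc(OC)cc1)C#C
F3 | step 15 | 1,8-bis(triethylsilyl) ether of F2 | CC[Si](CC)(CC)OC/C=C(\C)C[C@H](O[Si](C)(C)C(C)(C)C)/C=C(/C)[C@@H](O[Si](CC)(CC)CC)[C@H](OCc1ccc(OC)cc1)C#C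
F4 | step 15 | methyl ynoate from carboxylation of the alkyne terminus of F3 | CC[Si](CC)(CC)OC/C=C(\C)C[C@H](O[Si](C)(C)C(C)(C)C)/C=C(/C)[C@@H](O[Si](CC)(CC)CC)[C@H](OCc1ccc(OC)cc1)C#CC(=O)OC
F5 | step 15 | methyl 2-(hydroxymethyl)alk-2-enoate from F4 (alkene geometry as formed) | CC[Si](CC)(CC)OC/C=C(\C)C[C@H](O[Si](C)(C)C(C)(C)C)/C=C(/C)[C@@H](O[Si](CC)(CC)CC)[C@H](OCc1ccc(OC)cc1)C=C(CO)C(=O)OC
F6 | step 15 | methyl 2-(bromomethyl)alk-2-enoate from F5 | CC[Si](CC)(CC)OC/C=C(\C)C[C@H](O[Si](C)(C)C(C)(C)C)/C=C(/C)[C@@H](O[Si](CC)(CC)CC)[C@H](OCc1ccc(OC)cc1)C=C(CBr)C(=O)OC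
F7 | step 15 | bromo enal from selective oxidation of F6 | O=C/C=C(\C)C[C@H](O[Si](C)(C)C(C)(C)C)/C=C(/C)[C@@H](O[Si](CC)(CC)CC)[C@H](OCc1ccc(OC)cc1)C=C(CBr)C(=O)OC
F8 | step 12 | (R)-2-[(4-methoxybenzyl)oxy]penta-3,4-dienoic acid | C=C=C[C@@H](OCc1ccc(OC)cc1)C(O)=O
F9 | step 12 | (R)-N-methoxy-N-methyl-2-[(4-methoxybenzyl)oxy]penta-3,4-dienamide | C=C=C[C@@H](OCc1ccc(OC)cc1)C(=O)N(C)OC
F10 | step 12 | (2E,5S,6Z,9R)-5-[(tert-butyldimethylsilyl)oxy]-1-hydroxy-9-[(4-methoxybenzyl)oxy]-3,7-dimethyldodeca-2,6,10,11-tetraen-8-one | OC/C=C(\C)C[C@H](O[Si](C)(C)C(C)(C)C)/C=C(/C)C(=O)[C@H](OCc1ccc(OC)cc1)C=C=C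
F11 | step 17 | 8-O-{2-[bis(2,2,2-trifluoroethoxy)phosphoryl]propanoyl} derivative of 24 | C=C1C(=O)O[C@@H]2/C=C(\C)C[C@H](O[Si](C)(C)C(C)(C)C)/C=C(/C)[C@@H](O[Si](CC)(CC)CC)[C@H](OC(=O)C(C)P(=O)(OCC(F)(F)F)OCC(F)(F)F)[C@@H]12
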